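## Structural features

The target (C54H38O27) is an achiral phlorotannin of nine benzene rings. Four of them form a chain joined by ether oxygens (A to B1, B4 to C1, C4 to D1), two rings E hang on D2 and D6 through oxygen, and three 2,4,6-trihydroxyphenyl rings are attached by biaryl bonds (B' on B5, one ring F on E5 of each ring E). It carries 22 free phenolic hydroxyls and five ether oxygens. There is no stereocentre, and no biaryl axis is stereogenic because B' and F are symmetric about their axes, so no stereochemical relationship has to be set. The fragile part is the free polyphenol, which is electron-rich, oxidised by air in base and hard to purify; the diaryl ethers and biaryls themselves are robust. The real difficulty is steric and regiochemical: B1, C1 and E1 each sit between two oxygen-bearing carbons, D1 sits between two aryloxy groups, and each biaryl bond has four ortho oxygens, the worst case for metal-mediated coupling. The key step exploits the position of E1 between the hydroxylated carbons E2 and E6: those two oxygens are carried as formyl groups that activate a fluoride on E1 toward the D2 and D6 phenols, and a bromide on E4 stands in for the fourth oxygen. The same pattern recurs at B1 and C1, so one fluoro-dialdehyde can serve rings B, C and both rings E.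

## Logic of the disconnections

30 ⇒ 29. All 22 hydroxyls are traced back to methyl ethers. The free polyphenol cannot be carried through coupling chemistry, whereas 29 is a neutral compound that can be chromatographed. The demand is a final cleavage of 22 O–CH3 bonds that leaves the five diaryl ethers intact.

29 ⇒ 17 + 28. The C4–O bond of the C4–O–D1 ether is cut. This divides the molecule into a five-ring phenol and a four-ring bromide of similar size, and it places the halide on the unhindered ring C carbon (two ortho hydrogens). The demand is a copper-mediated etherification that accepts a phenol flanked by two aryloxy groups.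

17 ⇒ 16 ⇒ 15. Only protecting groups change: D1–OH comes from its benzyl ether, and the E4 methyl ethers from free E4 hydroxyls. Benzyl is the one group that differs from all the others, so D1 can be freed alone. The demand is that no halogen is present at the hydrogenolysis.

15 ⇒ 13 + 2 × 14. The two E5–F1 biaryl bonds are cut. Ring F then arrives intact as 14, and the free E4 hydroxyl of 13 directs the new bond to its ortho carbon; E3 and E5 are equivalent, so either gives the same product. The demand is one ortho arylation per ring E with cross-coupling favoured over homo-coupling.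

13 ⇒ 12 ⇒ 11 ⇒ 9. These are functional-group changes on ring E: E4–OH from E4–Br, the E2 and E6 methyl ethers from phenols, and those phenols from formyl groups by oxygen insertion. This turns an electron-rich ring that is hard to couple into an electron-poor one. The demand is aryl migration in four Baeyer–Villiger oxidations.

9 ⇒ 8 + 2 × 3. The D2–O–E1 and D6–O–E1 bonds are cut on the ring E side, so ring E is the electrophile and ring D the nucleophile. Both partners are symmetric and small. The demand is O-arylation at C–F in preference to reaction at the aldehydes.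

8 ⇒ 6 ⇒ 5 ⇒ 4. The two hydroxyls of 8 are again traced to formyl groups, which go back to the two ortho C–H bonds of 4. An ester-based route would need reduction and re-oxidation before the oxygen insertion; this one reaches 8 in three steps. The demand is double ortho formylation and double aryl migration.

3 ⇒ 2 ⇒ 1. The formyl groups come from the methyl groups by way of the benzal bromides. The halogen pattern is already in place in 1. The demand is clean fourfold benzylic bromination.

28 ⇒ 27 ⇒ 25 ⇒ 24 + 3. The C1–O bond of the B4–O–C1 ether is cut, with the same logic as for ring E: C1 lies between C2 and C6, and the bromide of 3 becomes the handle at C4. The demand is substitution by a phenol that has one ortho aryl group.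

24 ⇒ 23 + 14. The B5–B'1 bond is cut ortho to the free B4 hydroxyl. B3 and B5 are equivalent, so no regiochemical choice arises. The demand is that 14 competes successfully with ring A as the nucleophilic arene.

23 ⇒ 22 ⇒ 21 ⇒ 19 ⇒ 18 + 3. The B1–O bond of the A–O–B1 ether is cut on the ring B side, followed by the same oxygen insertion, methylation and bromide-to-hydroxyl exchange. Everything goes back to 18 and a third equivalent of 3.

## Other disconnections considered

Alternative 1: The B5–B'1 bond is made intramolecularly. Rings B and B' are first linked through a di-tert-butylsilylene bridge between the B6 and B'2 oxygens (bromide A2). Palladium catalysis then effects oxidative addition into C–Br, metalation–deprotonation at B5–H and reductive elimination, giving the seven-membered dibenzodioxasilepine A1.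
- In its favour: the tether fixes the site (B5, not B3), makes a tetra-ortho-substituted biaryl bond entropically easy, and uses no oxidant, so ring A is not at risk and a second arylation cannot occur. On regiocontrol and chemoselectivity it is better than the oxidative arylation chosen here.
- Against it: it needs a ring B whose B6 oxygen is free while B2 is methylated, but the dialdehyde-derived ring B has two equivalent oxygens. Making A2 means joining two hindered phenols on silicon without symmetric by-products. The C–H bond to be broken lies on an electron-rich ring, the unfavourable case for concerted metalation–deprotonation, and the closure runs through an eight-membered palladacycle.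
- Step economy: tether formation, arylation, desilylation and methylation make about four operations for one biaryl bond, against one in the chosen plan. The two E–F bonds would need the same detour twice or a second method. The two plans are equal in the bond formed.

Alternative 2: Both rings F are built from acyclic carbon. In the bis(siloxyalkyne) A4 each E5 carries a silyloxyethynyl group. Heating with 3-ethoxycyclobutenone A5 opens the cyclobutenone to a vinylketene, which adds to the ynol ether (F1–F2 and F5–F6). The new cyclobutenone then opens, and a six-electron electrocyclisation (F2–F3) with tautomerisation gives A3.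
- In its favour: the E5–F1 bond exists from the start as an aryl–alkyne bond, so no hindered biaryl coupling is needed. The cascade is thermal and metal-free, and over-arylation or oxidation cannot occur. On steric tolerance it is better than the chosen plan.
- Against it: A4 still needs a carbon substituent placed on E5 of each symmetric ring E, so the desymmetrisation problem is not avoided. The ynol silyl ether must be made on a doubly ortho-alkoxylated arene and is moisture-sensitive. A3 carries three different oxygen substituents on each ring F that are of no use here, since all become hydroxyl.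
- Step economy: four to five steps per ring F, against one step with intact 14. The plans are equal in that both end in the same global dealkylation.

Alternative 3: Ring C is built onto the D1 oxygen. The D1 phenol 17 is alkylated to an aryloxyacetic acid A9, which is converted to the 2-aryloxy vinamidinium salt A7. Base-mediated double condensation with 1,3-dimethoxyacetone A8 (enolate addition, loss of dimethylamine, repeat, aromatisation) forms C2–C3 and C5–C6 and gives the ring C phenol A6.
- In its favour: the most hindered ether link, C4–O–D1, is made by alkylation at an unhindered sp3 carbon, so no metal-mediated coupling at D1 is needed. For that bond it is better than the chosen Ullmann step.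
- Against it: forming A7 needs chloroiminium (Vilsmeier-type) conditions in a molecule that contains trimethoxyphenyl rings and ring D, which are themselves formylated by such reagents. The hindrance is moved, not removed: the 2,6-dimethoxyphenol of A6 must then be joined to B4, which carries the ortho ring B' and cannot be activated for substitution. That would be a coupling of a hindered phenol with a hindered halide, worse than the hindered phenol with an unhindered bromide in the chosen plan.
- Step economy: four steps build ring C, against three in the chosen plan, and the route becomes more linear. The plans are equal in atom count for ring C.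

Key step: step 6

Remark 1: the three biaryl axes each bear a ring that is symmetric about the axis, so the target has no stereogenic element and no step needs stereocontrol.
Remark 2: the formyl groups to be converted stand ortho to an alkoxy or aryloxy group and not to a free hydroxyl, so the oxygen insertion is run with a peracid (Baeyer–Villiger form of the Dakin oxidation) followed by methanolysis of the formate.

## Route

Step 1
Reactants: 1 5-bromo-2-fluoro-1,3-dimethylbenzene
Product: 2 5-bromo-1,3-bis(dibromomethyl)-2-fluorobenzene
Conditions: NBS (4.4 equiv), AIBN (cat.), PhCF3, reflux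
Reagents that add atoms: N-bromosuccinimide, O=C1CCC(=O)N1Br
Why: Wohl–Ziegler radical bromination; each methyl should take two bromines and then stop, because the third substitution is sterically and polar-disfavoured, and the aryl halides are inert to bromine radicals.

Step 2
Reactants: 2 5-bromo-1,3-bis(dibromomethyl)-2-fluorobenzene
Product: 3 5-bromo-2-fluoroisophthalaldehyde
Conditions: AgNO3, acetone–H2O, reflux
Reagents that add atoms: water, O
Why: Silver-assisted hydrolysis of benzal bromides to aldehydes; the medium is acidic and holds no nucleophile able to displace the activated fluoride.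

Step 3
Reactants: 4 4-methoxyphenol
Product: 5 2-hydroxy-5-methoxyisophthalaldehyde
Conditions: hexamethylenetetramine (4 equiv), CF3CO2H, reflux; then aq. HCl
Reagents that add atoms: hexamethylenetetramine, C1N2CN3CN1CN(C2)C3; water, O
Why: Twofold Duff formylation; the phenol is aminomethylated at both ortho positions (para is blocked by methoxy), each benzylamine is oxidised to an iminium ion by hydride transfer, and hydrolysis gives the dialdehyde.

Step 4
Reactants: 5 2-hydroxy-5-methoxyisophthalaldehyde
Product: 6 2-(benzyloxy)-5-methoxyisophthalaldehyde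
Conditions: BnBr, K2CO3, DMF, 60 °C
Reagents that add atoms: benzyl bromide, BrCc1ccccc1
Why: Williamson etherification; the phenol is acidified by two ortho formyl groups, is fully ionised by carbonate and is alkylated at oxygen.

Step 5
Reactants: 6 2-(benzyloxy)-5-methoxyisophthalaldehyde
Product: 8 2-(benzyloxy)-5-methoxybenzene-1,3-diol, via diformate 7 (not isolated)
Conditions: mCPBA (2.5 equiv), CH2Cl2, 0 °C to rt; then K2CO3, MeOH, rt
Reagents that add atoms: 3-chloroperoxybenzoic acid, O=C(OO)c1cccc(Cl)c1
Why: Baeyer–Villiger (Dakin-type) oxidation of both formyl groups; the ortho benzyloxy donor should favour aryl over hydride migration, and mild methanolysis of the diformate frees the resorcinol without touching the benzyl or methyl ether.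

Step 6
Reactants: 8 2-(benzyloxy)-5-methoxybenzene-1,3-diol; 3 5-bromo-2-fluoroisophthalaldehyde (2.1 equiv)
Product: 9 2,2'-{[2-(benzyloxy)-5-methoxy-1,3-phenylene]bis(oxy)}bis(5-bromoisophthalaldehyde)
Conditions: K2CO3, DMF, rt to 40 °C
Reagents that add atoms: none
Why: Twofold nucleophilic aromatic substitution by addition–elimination. Each phenoxide of 8 adds to the fluorine-bearing carbon of 3 to give a Meisenheimer anion whose charge is delocalised into both ortho formyl groups; loss of fluoride restores the arene, and the sequence repeats at the second phenoxide. The closest known reaction type is the etherification of phenols with 2-fluorobenzaldehydes under carbonate in a dipolar aprotic solvent. No ring is closed and no stereocentre is formed. The step needs O-arylation at C–F to win over addition to the aldehydes and over attack at bromide: addition of phenoxide oxygen to C=O is reversible and unproductive, fluoride loss is irreversible, and the bromide is meta to both formyl groups and so not activated. Regiochemistry is not in question, because 8 has two equivalent hydroxyls and 3 one activated carbon, and the benzyl ether between the nucleophilic oxygens is inert. The two ortho substituents that would block a copper-mediated coupling at E1 here accelerate the addition, so the polarity is deliberately the reverse of an Ullmann reaction.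

Step 7
Reactants: 9 2,2'-{[2-(benzyloxy)-5-methoxy-1,3-phenylene]bis(oxy)}bis(5-bromoisophthalaldehyde)
Product: 11 2,2'-{[2-(benzyloxy)-5-methoxy-1,3-phenylene]bis(oxy)}bis(5-bromobenzene-1,3-diol), via tetraformate 10 (not isolated)
Conditions: mCPBA (6 equiv), CH2Cl2, rt to 40 °C; then K2CO3, MeOH, 0 °C to rt
Reagents that add atoms: 3-chloroperoxybenzoic acid, O=C(OO)c1cccc(Cl)c1
Why: Fourfold Baeyer–Villiger oxidation of 2-aryloxybenzaldehydes; the ortho aryloxy oxygen should direct aryl migration in each Criegee adduct, and the formates are then removed by methanolysis. Ring D is flanked by electron-poor aryloxy groups and should resist the peracid.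

Step 8
Reactants: 11 2,2'-{[2-(benzyloxy)-5-methoxy-1,3-phenylene]bis(oxy)}bis(5-bromobenzene-1,3-diol)
Product: 12 2-(benzyloxy)-1,3-bis(4-bromo-2,6-dimethoxyphenoxy)-5-methoxybenzene
Conditions: MeI, K2CO3, DMF, rt
Reagents that add atoms: iodomethane, CI
Why: Williamson O-methylation of four phenols; the aryl bromides and ethers are inert.

Step 9
Reactants: 12 2-(benzyloxy)-1,3-bis(4-bromo-2,6-dimethoxyphenoxy)-5-methoxybenzene
Product: 13 4,4'-{[2-(benzyloxy)-5-methoxy-1,3-phenylene]bis(oxy)}bis(3,5-dimethoxyphenol)
Conditions: Pd2(dba)3 (cat.), tBuXPhos, KOH, 1,4-dioxane–H2O, 100 °C; then aq. HCl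
Reagents that add atoms: potassium hydroxide, [K+].[OH-]
Why: Palladium-catalysed hydroxylation of aryl bromides (oxidative addition to zerovalent palladium, exchange of bromide for hydroxide, C–O reductive elimination from the bulky biarylphosphine complex); both bromides have two ortho hydrogens and are unhindered.

Step 10
Reactants: 13 4,4'-{[2-(benzyloxy)-5-methoxy-1,3-phenylene]bis(oxy)}bis(3,5-dimethoxyphenol); 14 1,3,5-trimethoxybenzene (6 equiv)
Product: 15 4,4'-{[2-(benzyloxy)-5-methoxy-1,3-phenylene]bis(oxy)}bis[3,5-dimethoxy-2-(2,4,6-trimethoxyphenyl)phenol]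
Conditions: FeCl3 (20 mol %), t-BuOOt-Bu, (CF3)2CHOH, rt
Reagents that add atoms: none
Why: Iron-catalysed oxidative phenol–arene cross-coupling; each phenol is oxidised at trivalent iron to a bound phenoxyl species, which is attacked at its ortho carbon (para is blocked by the aryloxy group) by the excess nucleophilic arene 14, and a second oxidation restores the phenol. E3 and E5 are equivalent, and the first aryl group should shield the ring against a second arylation.

Step 11
Reactants: 15 4,4'-{[2-(benzyloxy)-5-methoxy-1,3-phenylene]bis(oxy)}bis[3,5-dimethoxy-2-(2,4,6-trimethoxyphenyl)phenol]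
Product: 16 2-(benzyloxy)-5-methoxy-1,3-bis[2,4,6-trimethoxy-3-(2,4,6-trimethoxyphenyl)phenoxy]benzene
Conditions: MeI, K2CO3, DMF, 40 °C
Reagents that add atoms: iodomethane, CI
Why: Williamson O-methylation; it removes the two free phenols that would compete in the later etherification.

Step 12
Reactants: 16 2-(benzyloxy)-5-methoxy-1,3-bis[2,4,6-trimethoxy-3-(2,4,6-trimethoxyphenyl)phenoxy]benzene
Product: 17 4-methoxy-2,6-bis[2,4,6-trimethoxy-3-(2,4,6-trimethoxyphenyl)phenoxy]phenol
Conditions: H2 (1 atm), Pd/C, EtOAc–MeOH, rt
Reagents that add atoms: none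
Why: Hydrogenolysis of the single benzyl ether; no halogen or reducible group remains, and the methyl and diaryl ethers are stable.

Step 13
Reactants: 18 3,5-dimethoxyphenol; 3 5-bromo-2-fluoroisophthalaldehyde
Product: 19 5-bromo-2-(3,5-dimethoxyphenoxy)isophthalaldehyde
Conditions: K2CO3, DMF, rt
Reagents that add atoms: none
Why: The same formyl-activated SNAr as in step 6, here forming the A–O–B1 bond; fluoride loss is irreversible and the bromide is not activated.

Step 14
Reactants: 19 5-bromo-2-(3,5-dimethoxyphenoxy)isophthalaldehyde
Product: 21 5-bromo-2-(3,5-dimethoxyphenoxy)benzene-1,3-diol, via diformate 20 (not isolated)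
Conditions: mCPBA (2.5 equiv), CH2Cl2, 0 °C to rt; then K2CO3, MeOH
Reagents that add atoms: 3-chloroperoxybenzoic acid, O=C(OO)c1cccc(Cl)c1
Why: Baeyer–Villiger oxidation of both formyl groups with aryl migration directed by the ortho aryloxy group, then formate methanolysis.

Step 15
Reactants: 21 5-bromo-2-(3,5-dimethoxyphenoxy)benzene-1,3-diol
Product: 22 5-bromo-2-(3,5-dimethoxyphenoxy)-1,3-dimethoxybenzene
Conditions: MeI, K2CO3, DMF, rt
Reagents that add atoms: iodomethane, CI
Why: Williamson O-methylation of both phenols.

Step 16
Reactants: 22 5-bromo-2-(3,5-dimethoxyphenoxy)-1,3-dimethoxybenzene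
Product: 23 4-(3,5-dimethoxyphenoxy)-3,5-dimethoxyphenol
Conditions: Pd2(dba)3 (cat.), tBuXPhos, KOH, 1,4-dioxane–H2O, 100 °C; then aq. HCl
Reagents that add atoms: potassium hydroxide, [K+].[OH-]
Why: Palladium-catalysed hydroxylation of an unhindered aryl bromide, as in step 9.

Step 17
Reactants: 23 4-(3,5-dimethoxyphenoxy)-3,5-dimethoxyphenol; 14 1,3,5-trimethoxybenzene (3 equiv)
Product: 24 4-(3,5-dimethoxyphenoxy)-3,5-dimethoxy-2-(2,4,6-trimethoxyphenyl)phenol
Conditions: FeCl3 (10 mol %), t-BuOOt-Bu, (CF3)2CHOH, rt
Reagents that add atoms: none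
Why: Iron-catalysed oxidative phenol–arene cross-coupling at the ortho carbon of the B4 phenol, as in step 10. Ring A is a weaker nucleophile than 14 (one of its oxygens is a twisted aryloxy) and 14 is used in excess, so cross-coupling with 14 should dominate.

Step 18
Reactants: 24 4-(3,5-dimethoxyphenoxy)-3,5-dimethoxy-2-(2,4,6-trimethoxyphenyl)phenol; 3 5-bromo-2-fluoroisophthalaldehyde
Product: 25 5-bromo-2-[4-(3,5-dimethoxyphenoxy)-3,5-dimethoxy-2-(2,4,6-trimethoxyphenyl)phenoxy]isophthalaldehyde
Conditions: K2CO3, DMF, 40 °C
Reagents that add atoms: none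
Why: Formyl-activated SNAr forming the B4–O–C1 bond; addition to the doubly activated C–F carbon should tolerate the single ortho aryl group on the phenoxide.

Step 19
Reactants: 25 5-bromo-2-[4-(3,5-dimethoxyphenoxy)-3,5-dimethoxy-2-(2,4,6-trimethoxyphenyl)phenoxy]isophthalaldehyde
Product: 27 5-bromo-2-[4-(3,5-dimethoxyphenoxy)-3,5-dimethoxy-2-(2,4,6-trimethoxyphenyl)phenoxy]benzene-1,3-diol, via diformate 26 (not isolated)
Conditions: mCPBA (2.3 equiv), CH2Cl2, 0 °C; then K2CO3, MeOH
Reagents that add atoms: 3-chloroperoxybenzoic acid, O=C(OO)c1cccc(Cl)c1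
Why: Baeyer–Villiger oxidation of both formyl groups, then methanolysis. The peracid is kept near stoichiometric and cold, because addition to the aldehyde should be faster than hydroxylation of the trimethoxyphenyl ring.

Step 20
Reactants: 27 5-bromo-2-[4-(3,5-dimethoxyphenoxy)-3,5-dimethoxy-2-(2,4,6-trimethoxyphenyl)phenoxy]benzene-1,3-diol
Product: 28 5-bromo-2-[4-(3,5-dimethoxyphenoxy)-3,5-dimethoxy-2-(2,4,6-trimethoxyphenyl)phenoxy]-1,3-dimethoxybenzene
Conditions: MeI, K2CO3, DMF, rt
Reagents that add atoms: iodomethane, CI
Why: Williamson O-methylation of both phenols, which completes the A–B–B'–C bromide.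

Step 21
Reactants: 17 4-methoxy-2,6-bis[2,4,6-trimethoxy-3-(2,4,6-trimethoxyphenyl)phenoxy]phenol; 28 5-bromo-2-[4-(3,5-dimethoxyphenoxy)-3,5-dimethoxy-2-(2,4,6-trimethoxyphenyl)phenoxy]-1,3-dimethoxybenzene
Product: 29 docosa-O-methyl ether of the target
Conditions: CuI (20 mol %), picolinic acid (40 mol %), K3PO4, DMSO, 110 °C
Reagents that add atoms: none
Why: Ullmann-type diaryl ether synthesis; picolinate-ligated monovalent copper binds the phenoxide and couples it with the aryl bromide. This ligand system is the one suited to ortho-disubstituted phenols, and the bromide has two ortho hydrogens, so the hindrance lies on the nucleophile only.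

Step 22
Reactants: 29 docosa-O-methyl ether of the target
Product: 30 CNP0117322.0
Conditions: BBr3 (large excess), CH2Cl2, −78 °C to rt; then MeOH, H2O
Reagents that add atoms: none
Why: Lewis-acid cleavage of aryl methyl ethers (boron coordination, bromide attack at methyl, hydrolysis of the aryl borates); diaryl ethers and biaryl bonds are not cleaved by BBr3.

## Compound list

1 | 5-bromo-2-fluoro-1,3-dimethylbenzene | Cc1cc(Br)cc(C)c1F | starting material
2 | 5-bromo-1,3-bis(dibromomethyl)-2-fluorobenzene | BrC(Br)c1cc(Br)cc(C(Br)Br)c1F | intermediate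
3 | 5-bromo-2-fluoroisophthalaldehyde | O=Cc1cc(Br)cc(C=O)c1F | intermediate
4 | 4-methoxyphenol | COc1ccc(O)cc1 | starting material
5 | 2-hydroxy-5-methoxyisophthalaldehyde | COc1cc(C=O)c(O)c(C=O)c1 | intermediate
6 | 2-(benzyloxy)-5-methoxyisophthalaldehyde | COc1cc(C=O)c(OCc2ccccc2)c(C=O)c1 | intermediate
7 | 2-(benzyloxy)-5-methoxy-1,3-phenylene diformate (formed in the flask) | COc1cc(OC=O)c(OCc2ccccc2)c(OC=O)c1 | intermediate
8 | 2-(benzyloxy)-5-methoxybenzene-1,3-diol | COc1cc(O)c(OCc2ccccc2)c(O)c1 | intermediate
9 | ring D bis(ether) tetra-aldehyde dibromide | COc1cc(Oc2c(C=O)cc(Br)cc2C=O)c(OCc2ccccc2)c(Oc2c(C=O)cc(Br)cc2C=O)c1 | intermediate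
10 | tetraformate of 11 (formed in the flask) | COc1cc(Oc2c(OC=O)cc(Br)cc2OC=O)c(OCc2ccccc2)c(Oc2c(OC=O)cc(Br)cc2OC=O)c1 | intermediate
11 | ring D bis(ether) tetraphenol dibromide | COc1cc(Oc2c(O)cc(Br)cc2O)c(OCc2ccccc2)c(Oc2c(O)cc(Br)cc2O)c1 | intermediate
12 | 2-(benzyloxy)-1,3-bis(4-bromo-2,6-dimethoxyphenoxy)-5-methoxybenzene | COc1cc(Oc2c(OC)cc(Br)cc2OC)c(OCc2ccccc2)c(Oc2c(OC)cc(Br)cc2OC)c1 | intermediate
13 | ring D bis(ether) bis(E4 phenol) | COc1cc(Oc2c(OC)cc(O)cc2OC)c(OCc2ccccc2)c(Oc2c(OC)cc(O)cc2OC)c1 | intermediate
14 | 1,3,5-trimethoxybenzene | COc1cc(OC)cc(OC)c1 | starting material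
15 | bis(E–F biaryl) bis(E4 phenol) | COc1cc(Oc2c(OC)cc(O)c(-c3c(OC)cc(OC)cc3OC)c2OC)c(OCc2ccccc2)c(Oc2c(OC)cc(O)c(-c3c(OC)cc(OC)cc3OC)c2OC)c1 | intermediate
16 | benzyl ether of the D–E–F fragment | COc1cc(Oc2c(OC)cc(OC)c(-c3c(OC)cc(OC)cc3OC)c2OC)c(OCc2ccccc2)c(Oc2c(OC)cc(OC)c(-c3c(OC)cc(OC)cc3OC)c2OC)c1 | intermediate
17 | D1 phenol of the D–E–F fragment | COc1cc(Oc2c(OC)cc(OC)c(-c3c(OC)cc(OC)cc3OC)c2OC)c(O)c(Oc2c(OC)cc(OC)c(-c3c(OC)cc(OC)cc3OC)c2OC)c1 | intermediate
18 | 3,5-dimethoxyphenol | COc1cc(O)cc(OC)c1 | starting material
19 | 5-bromo-2-(3,5-dimethoxyphenoxy)isophthalaldehyde | COc1cc(OC)cc(Oc2c(C=O)cc(Br)cc2C=O)c1 | intermediate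
20 | diformate of 21 (formed in the flask) | COc1cc(OC)cc(Oc2c(OC=O)cc(Br)cc2OC=O)c1 | intermediate
21 | 5-bromo-2-(3,5-dimethoxyphenoxy)benzene-1,3-diol | COc1cc(OC)cc(Oc2c(O)cc(Br)cc2O)c1 | intermediate
22 | 5-bromo-2-(3,5-dimethoxyphenoxy)-1,3-dimethoxybenzene | COc1cc(OC)cc(Oc2c(OC)cc(Br)cc2OC)c1 | intermediate
23 | 4-(3,5-dimethoxyphenoxy)-3,5-dimethoxyphenol | COc1cc(OC)cc(Oc2c(OC)cc(O)cc2OC)c1 | intermediate
24 | 4-(3,5-dimethoxyphenoxy)-3,5-dimethoxy-2-(2,4,6-trimethoxyphenyl)phenol | COc1cc(OC)cc(Oc2c(OC)cc(O)c(-c3c(OC)cc(OC)cc3OC)c2OC)c1 | intermediate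
25 | A–B–B'–C dialdehyde bromide | COc1cc(OC)cc(Oc2c(OC)cc(Oc3c(C=O)cc(Br)cc3C=O)c(-c3c(OC)cc(OC)cc3OC)c2OC)c1 | intermediate
26 | diformate of 27 (formed in the flask) | COc1cc(OC)cc(Oc2c(OC)cc(Oc3c(OC=O)cc(Br)cc3OC=O)c(-c3c(OC)cc(OC)cc3OC)c2OC)c1 | intermediate
27 | A–B–B'–C diphenol bromide | COc1cc(OC)cc(Oc2c(OC)cc(Oc3c(O)cc(Br)cc3O)c(-c3c(OC)cc(OC)cc3OC)c2OC)c1 | intermediate
28 | A–B–B'–C bromide | COc1cc(OC)cc(Oc2c(OC)cc(Oc3c(OC)cc(Br)cc3OC)c(-c3c(OC)cc(OC)cc3OC)c2OC)c1 | intermediate
29 | docosa-O-methyl ether of the target | COc1cc(OC)cc(Oc2c(OC)cc(Oc3c(OC)cc(Oc4c(Oc5c(OC)cc(OC)c(-c6c(OC)cc(OC)cc6OC)c5OC)cc(OC)cc4Oc4c(OC)cc(OC)c(-c5c(OC)cc(OC)cc5OC)c4OC)cc3OC)c(-c3c(OC)cc(OC)cc3OC)c2OC)c1 | intermediate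
30 | CNP0117322.0 | Oc1cc(O)cc(Oc2c(O)cc(Oc3c(O)cc(Oc4c(Oc5c(O)cc(O)c(-c6c(O)cc(O)cc6O)c5O)cc(O)cc4Oc4c(O)cc(O)c(-c5c(O)cc(O)cc5O)c4O)cc3O)c(-c3c(O)cc(O)cc3O)c2O)c1 | target

## Step count and least certain steps

Total: 22 steps. Longest linear sequence: 12 steps (steps 3–12, 21, 22 from 4; the branch through steps 1, 2, 13–20, 21, 22 from 1 is equally long).

Step 6 (key step).
- Risk: the dianion of 8 is a phloroglucinol-type ambident nucleophile. Its ring carbons D3 and D5 may add to the unhindered formyl groups and then lose water, which would turn a reversible side reaction into an irreversible one. The second substitution may also stall once ring D carries one bulky, electron-poor aryloxy group.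
- Fallback: activate the fluoride with esters, which do not condense with carbon nucleophiles. Setting out from 1, KMnO4 oxidation gives 5-bromo-2-fluoroisophthalic acid F1. Esterification (MeOH, H2SO4) gives dimethyl 5-bromo-2-fluoroisophthalate F2. Substitution with 8 (Cs2CO3, DMF, 90 °C) gives the tetramethyl ester F3. Reduction with i-Bu2AlH gives the tetrakis(hydroxymethyl) compound F4, and MnO2 oxidation returns to the route at 9.

Step 7.
- Risk: the migrating ring bears a bromide and a second formyl group, so hydride may migrate instead of aryl in some of the four Criegee adducts, giving carboxylic acids. Partial conversion over four sites would give mixtures.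
- Fallback: use methyl ketones, in which only the aryl group can migrate usefully. Setting out from 9, addition of MeMgBr to all four formyl groups gives the tetrakis(1-hydroxyethyl) compound F5 as a mixture of diastereomers that converge. MnO2 oxidation gives the tetraacetyl compound F6. Baeyer–Villiger oxidation (mCPBA, CF3CO2H) gives the tetraacetate F7, and methanolysis (K2CO3, MeOH) returns to the route at 11.

Step 10.
- Risk: the 4-aryloxyphenol rings may be over-oxidised to quinones with expulsion of the para aryloxy group, which would break the D–O–E ethers. Phenol homo-coupling, a second arylation at E3 and capture of the oxidised phenol by ring D are also possible.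
- Fallback: a non-oxidative ortho arylation by ligand coupling (Pinhey arylation), which is specific to the phenol ring. Setting out from 14, direct plumbation with Pb(OAc)4 in CHCl3 gives (2,4,6-trimethoxyphenyl)lead triacetate F8. Treating 13 with F8 and pyridine in CHCl3 at 40 °C returns to the route at 15. The same reagent would serve for step 17.

Step 21.
- Risk: the phenoxide of 17, flanked by two large aryloxy groups, may fail to enter the copper cycle. The bromide 28 would then be lost by reduction or homo-coupling at the temperature required.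
- Fallback: an oxidative copper coupling at room temperature (Chan–Lam), which is known to accept doubly ortho-substituted phenols. Setting out from 28, bromine–lithium exchange (n-BuLi, −78 °C), B(Oi-Pr)3 and aqueous HCl give the arylboronic acid F9. Coupling with 17 under Cu(OAc)2, pyridine, 4 Å molecular sieves and air in CH2Cl2 returns to the route at 29.

Step 22.
- Risk: cleavage of the 22 methyl ethers may stay incomplete because partly deprotected borates precipitate, and the free polyphenol may be oxidised by air during isolation.
- Fallback: secure the product as its peracetate. Setting out from 29, the crude material from BBr3 is acetylated at once (Ac2O, pyridine) to the docosaacetate F10, which can be chromatographed and separated from under-demethylated fractions for recycling. Deacetylation under argon (NaOMe cat., degassed MeOH, then acidic resin) returns to the route at 30.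

## Further compounds

F1 | step 6 | 5-bromo-2-fluoroisophthalic acid | O=C(O)c1cc(Br)cc(C(=O)O)c1F
F2 | step 6 | dimethyl 5-bromo-2-fluoroisophthalate | COC(=O)c1cc(Br)cc(C(=O)OC)c1F
F3 | step 6 | tetramethyl ester analogue of 9 | COc1cc(Oc2c(C(=O)OC)cc(Br)cc2C(=O)OC)c(OCc2ccccc2)c(Oc2c(C(=O)OC)cc(Br)cc2C(=O)OC)c1
F4 | step 6 | tetrakis(hydroxymethyl) analogue of 9 | COc1cc(Oc2c(CO)cc(Br)cc2CO)c(OCc2ccccc2)c(Oc2c(CO)cc(Br)cc2CO)c1
F5 | step 7 | tetrakis(1-hydroxyethyl) analogue of 9 (mixture of diastereomers) | COc1cc(Oc2c(C(C)O)cc(Br)cc2C(C)O)c(OCc2ccccc2)c(Oc2c(C(C)O)cc(Br)cc2C(C)O)c1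
F6 | step 7 | tetraacetyl analogue of 9 | COc1cc(Oc2c(C(C)=O)cc(Br)cc2C(C)=O)c(OCc2ccccc2)c(Oc2c(C(C)=O)cc(Br)cc2C(C)=O)c1
F7 | step 7 | tetraacetate of 11 | COc1cc(Oc2c(OC(C)=O)cc(Br)cc2OC(C)=O)c(OCc2ccccc2)c(Oc2c(OC(C)=O)cc(Br)cc2OC(C)=O)c1
F8 | step 10 | (2,4,6-trimethoxyphenyl)lead triacetate | COc1cc(OC)c([Pb](OC(C)=O)(OC(C)=O)OC(C)=O)c(OC)c1
F9 | step 21 | arylboronic acid derived from 28 | COc1cc(OC)cc(Oc2c(OC)cc(Oc3c(OC)cc(B(O)O)cc3OC)c(-c3c(OC)cc(OC)cc3OC)c2OC)c1
F10 | step 22 | docosaacetate of 30 | CC(=O)Oc1cc(OC(C)=O)cc(Oc2c(OC(C)=O)cc(Oc3c(OC(C)=O)cc(Oc4c(Oc5c(OC(C)=O)cc(OC(C)=O)c(-c6c(OC(C)=O)cc(OC(C)=O)cc6OC(C)=O)c5OC(C)=O)cc(OC(C)=O)cc4Oc4c(OC(C)=O)cc(OC(C)=O)c(-c5c(OC(C)=O)cc(OC(C)=O)cc5OC(C)=O)c4OC(C)=O)cc3OC(C)=O)c(-c3c(OC(C)=O)cc(OC(C)=O)cc3OC(C)=O)c2OC(C)=O)c1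
A1 | alternative 1 | silylene-bridged B–B' biaryl (dibenzodioxasilepine) | COc1cc(OC)cc(Oc2c(OC)cc(OCc3ccccc3)c3c2O[Si](C(C)(C)C)(C(C)(C)C)Oc2cc(OC)cc(OC)c2-3)c1
A2 | alternative 1 | silylene-tethered aryl bromide | COc1cc(OC)cc(Oc2c(OC)cc(OCc3ccccc3)cc2O[Si](C(C)(C)C)(C(C)(C)C)Oc2cc(OC)cc(OC)c2Br)c1
A3 | alternative 2 | ring D bis(ether) with both E–F biaryls from benzannulation | COc1cc(Oc2c(OC)cc(OC)c(-c3c(O)cc(OCC)cc3O[Si](C(C)C)(C(C)C)C(C)C)c2OC)c(OCc2ccccc2)c(Oc2c(OC)cc(OC)c(-c3c(O)cc(OCC)cc3O[Si](C(C)C)(C(C)C)C(C)C)c2OC)c1
A4 | alternative 2 | bis(siloxyalkyne) | COc1cc(Oc2c(OC)cc(OC)c(C#CO[Si](C(C)C)(C(C)C)C(C)C)c2OC)c(OCc2ccccc2)c(Oc2c(OC)cc(OC)c(C#CO[Si](C(C)C)(C(C)C)C(C)C)c2OC)c1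
A5 | alternative 2 | 3-ethoxycyclobut-2-en-1-one | CCOC1=CC(=O)C1
A6 | alternative 3 | ring C phenol carrying rings D, E and F | COc1cc(Oc2c(Oc3c(OC)cc(OC)c(-c4c(OC)cc(OC)cc4OC)c3OC)cc(OC)cc2Oc2c(OC)cc(OC)c(-c3c(OC)cc(OC)cc3OC)c2OC)cc(OC)c1O
A7 | alternative 3 | 2-aryloxy vinamidinium hexafluorophosphate | CN(C)C=C(Oc1c(Oc2c(OC)cc(OC)c(-c3c(OC)cc(OC)cc3OC)c2OC)cc(OC)cc1Oc1c(OC)cc(OC)c(-c2c(OC)cc(OC)cc2OC)c1OC)C=[N+](C)C.F[P-](F)(F)(F)(F)F
A8 | alternative 3 | 1,3-dimethoxyacetone | COCC(=O)COC
A9 | alternative 3 | aryloxyacetic acid from the D1 phenol | O=C(O)COc1c(Oc2c(OC)cc(OC)c(-c3c(OC)cc(OC)cc3OC)c2OC)cc(OC)cc1Oc1c(OC)cc(OC)c(-c2c(OC)cc(OC)cc2OC)c1OC
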